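## Analysis of the target

Compound 23 (numbering as in the steps below) is a depside: two benzoyl units joined by one aryl ester, with no fused ring. It has no stereocentre and no double-bond geometry, so no stereochemical relationship has to be set. Ring A is a benzoic acid with the free carboxyl on C1, a methoxy group on C2, the ester oxygen on C4 and an n-pentyl chain on C6. Ring B is a 2,4-dimethoxy-6-propylbenzoyl group bound through its carbonyl to O4 of ring A. The depside ester is a phenolic ester and is cleaved by hydroxide or alkoxide. The free acid of ring A sits between two ortho substituents on an electron-rich ring and is prone to protodecarboxylation under acid and heat. The difficulty is therefore the order of events on ring A, where the C1 carboxyl, O2 and O4 must become acid, methyl ether and aryl ester, the acid must be unmasked last under neutral conditions, and both acyl transfers are hindered by double ortho substitution. The plan rests on ring A being the folded form of a 3,5,7-trioxododecanoyl chain, in which ring C1 is chain C2, the oxygens on ring C2 and C4 are the chain C3 and C5 carbonyls, ring C6 is chain C7 and the pentyl group is chain C8 to C12, so that forming the single bond between C1 and C6 of ring A closes the ring.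

## Retrosynthetic reasoning

**Benzyl ester.** Target 23 is traced back to benzyl ester 22 by cutting the benzylic C–O bond. The acid cannot be carried free through acylation and methylation, and it cannot be released by saponification because the depside ester would be cleaved first. Hydrogenolysis is neutral and leaves aryl esters alone, so the forward step only has to break one C–O bond.

**Methyl ether at O2.** In 22 the O–CH3 bond at C2 of ring A is cut, giving phenol 21. The methylation is placed after the ring union on purpose: while O2 is a free hydroxyl it is tied to the neighbouring ester carbonyl by a hydrogen bond, and this is what distinguishes O2 from O4 in the preceding step. The forward reaction must alkylate a chelated phenol without damaging the depside link.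

**Depside ester.** The C(=O)–O bond between the rings is cut, giving resorcylate 13 and aroyl chloride 20. It is the only bond joining the two halves, so this cut gives full convergence and lets each ring be built separately. The forward reaction must acylate O4 and not O2.

**Ring A (key disconnection).** In 13 the bond between C1 and C6 of ring A is cut and the arene is unfolded, through aldol 12, into the open-chain triketo ester 11. This cut is preferred to any other ring bond because every substituent is then accounted for by the chain: the two hydroxyls are carbonyls, the pentyl group is the chain end, and the ester is C1. Ester 11 is not isolated: its ester C–O bond leads back to acylketene 10 and benzyl alcohol 9, and 10 is the thermal fragmentation product of diketo-dioxinone 8. The gain is that ring, substitution pattern and benzyl ester all come from one stable precursor in one operation. The forward reaction must steer the chain into the C2-to-C7 aldol and not into its other closure modes.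

**Side chain of 8.** Compound 8 is cut between C3 and C4 of its 2,4-dioxononyl chain, giving keto-dioxinone 3 (reacting as dianion 6) and Weinreb amide 5, which comes from hexanoyl chloride 4. This places a simple six-carbon acyl donor against the terminal carbon of a dianion, its most nucleophilic site. A cut one carbonyl further in would need an enolisable β-keto acyl donor. The amide holds the tetrahedral adduct 7 until work-up, so the acidic product cannot quench the dianion.

**Keto-dioxinone.** Compound 3 is cut between C1 and C2 of the oxopropyl group, leading to dioxinone 1, which reacts as its dienolate 2 with an acetyl electrophile.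

**Ring B.** Chloride 20 comes from acid 19 and this from aldehyde 18 by changes at the carbonyl carbon only. In 18 the ring–CHO bond is cut, via iminium salt 17, back to 16. Electrophilic formylation enters para to one methoxy group and ortho to the other and to the propyl chain, which is exactly the ring B pattern. Arene 16 comes from alkene 15 by saturation, and the C=C bond of 15 is cut to aldehyde 14 and a two-carbon phosphorus ylide.

## Alternatives that were turned down

Alternative 1: Ring B, not ring A, is taken apart at its C1–C6 and C2–C3 bonds, which leads to dimethyl malonate A1 and (E)-hept-3-en-2-one A2. In the forward key step an alkoxide would add A1 to the β-carbon of A2, and the methyl ketone enolate would then close onto one ester in a Claisen condensation, giving methyl 2-hydroxy-4-oxo-6-propylcyclohex-2-ene-1-carboxylate A3 as the racemic trans compound. Oxidative aromatisation of A3 would give methyl 2,4-dihydroxy-6-propylbenzoate A4, and double O-methylation and ester hydrolysis would lead to acid 19. In its favour, the reagents are cheap and the carboxyl carbon arrives with the malonate, so there is no formylation regiochemistry and no aldehyde oxidation on an electron-rich ring; on these two points it is stronger than the ring B sequence chosen here. Against it, ring A3 is formed one oxidation level below the arene, and dehydrogenation of such enolised diones with halogen-type oxidants tends to halogenate the ring. The methyl ester of A4 lies between two ortho substituents, and the forcing hydrolysis it needs is the condition under which such acids decarboxylate. The sequence also spends its ring-forming step on the half with no selectivity problem and leaves ring A unmade. In comparison, about five operations lead to chloride 20 either way, so nothing is saved, whereas the chosen strategy delivers ring A with its benzyl ester and two distinguishable hydroxyls in one step, with no redox adjustment of a ring.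

Alternative 2: Ring A is cut at C1–C2 and C5–C6, which gives benzyl oct-2-ynoate A5 and 1,1-dimethoxy-3-(trimethylsilyloxy)buta-1,3-diene A6. The forward key step is a thermal [4+2] cycloaddition in which the unsubstituted terminus of A6 bonds to the pentyl-bearing alkyne carbon of A5 and the ketene acetal carbon of A6 to the ester-bearing carbon of A5. Loss of one methoxy group and of the silyl group would then give benzyl 4-hydroxy-2-methoxy-6-pentylbenzoate A7. In its favour, A7 already has O2 methylated and O4 free; on this point it is stronger than the chosen strategy, because it needs no selective acylation, no methylation next to a depside ester, and one step fewer after ring formation. Against it, ynoate A5 carries a β-alkyl group and is a sluggish dienophile that needs prolonged heating, while diene A6 is hydrolytically and thermally fragile and must be made and used in excess. Stepwise conjugate addition without ring closure and premature desilylation compete, and both partners have to be prepared, so A7 is not reached in fewer steps than 13. In comparison, the chosen strategy closes the ring intramolecularly at room temperature, with regiochemistry fixed by the constitution of the chain and aromatisation as driving force; it pays one extra step (methylation) and relies on the hydrogen-bonded 2-OH for differentiation.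

Alternative 3: Both the ring B C1–carbonyl bond and the carbonyl–oxygen bond are cut, which gives 2-iodo-1,5-dimethoxy-3-propylbenzene A8, carbon monoxide A9 and phenol A7. The forward key step is a palladium-catalysed aryloxycarbonylation with a wide-bite-angle diphosphine and an amine base (oxidative addition of A8, insertion of A9, acyl–oxygen bond formation with A7), which would give benzyl 4-[(2,4-dimethoxy-6-propylbenzoyl)oxy]-2-methoxy-6-pentylbenzoate A10; ester A10 is the same compound as 22. In its favour, ring B would need only iodination of 16 to reach A8, two steps fewer than formylation, oxidation and chlorination, and the coupling runs under neutral conditions; on step count for ring B it is stronger. Against it, the step is an end-game coupling and builds no ring. It presupposes A7 with O2 already methylated, which would have to come from alternative 2 or from 13 by a protecting-group detour. Iodide A8 is electron-rich and doubly ortho-substituted, which slows oxidative addition to zerovalent palladium and the insertion of A9. Phenoxides are poorer partners than alkoxides in the acyl–oxygen bond-forming step, and hydrodeiodination of A8 competes. In comparison, the chosen route makes the ester bond of A10 by classical acyl substitution, whose outcome is not in doubt, and places its risk in the ring construction, where it is controlled by a long-established reaction type.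

Key step: step 4

Remark on the chemistry: in step 4 the chain atoms of 11 are numbered from the ester carbonyl (C1) to the terminal methyl (C12). Ring A atoms are numbered from the carboxyl-bearing carbon (C1) to the pentyl-bearing carbon (C6). Alkene 15 is carried as an E/Z mixture, which is immaterial because it is hydrogenated in step 6.

## Route

Step 1
Reactants: 1 2,2,6-trimethyl-4H-1,3-dioxin-4-one
Product: 3 2,2-dimethyl-6-(2-oxopropyl)-4H-1,3-dioxin-4-one, via lithium 2,2-dimethyl-6-methylidene-6H-1,3-dioxin-4-olate 2 (not isolated)
Conditions: LiN(SiMe3)2 (1.05 equiv), THF, −78 °C; then AcCl (0.5 equiv), −78 → 0 °C; then 1 M HCl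
Reagents that add atoms: acetyl chloride, CC(Cl)=O
Why: LiN(SiMe3)2 removes a proton from the 6-methyl group of 1 to give dienolate 2, which is C-acylated at its terminal carbon by the acid chloride (vinylogous Claisen-type acylation of a dioxinone dienolate). Product 3 is more acidic than 1, so half of the dienolate serves as base and returns as 1 on work-up, which is why the acid chloride is the limiting reagent.

Step 2
Reactants: 4 hexanoyl chloride
Product: 5 N-methoxy-N-methylhexanamide
Conditions: MeNH(OMe)·HCl, pyridine, CH2Cl2, 0 °C → rt
Reagents that add atoms: N,O-dimethylhydroxylamine hydrochloride, CNOC.Cl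
Why: Acylation of an amine by an acid chloride (Weinreb amide formation). The N-methoxy-N-methyl amide is chosen because its adduct with a carbon nucleophile does not collapse before work-up.

Step 3
Reactants: 3 2,2-dimethyl-6-(2-oxopropyl)-4H-1,3-dioxin-4-one; 5 N-methoxy-N-methylhexanamide
Product: 8 6-(2,4-dioxononyl)-2,2-dimethyl-4H-1,3-dioxin-4-one, via dilithium bis-enolate 6 (not isolated), via dilithium tetrahedral adduct 7 (not isolated)
Conditions: LiN(iPr)2 (2.1 equiv), THF, −78 °C; then 5, −78 → −30 °C; then 1 M HCl
Reagents that add atoms: none
Why: Two equivalents of LiN(iPr)2 deprotonate 3 first at the doubly activated methylene and then at the terminal methyl, and dianion 6 reacts at the last-formed, most nucleophilic terminal carbon (Claisen-type acylation of a β-dicarbonyl dianion with a Weinreb amide). The amide holds adduct 7 as a lithium chelate, so the acidic diketone is released only on acid quench and neither over-addition nor proton transfer to unreacted dianion should occur.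

Step 4
Reactants: 8 6-(2,4-dioxononyl)-2,2-dimethyl-4H-1,3-dioxin-4-one; 9 benzyl alcohol
Product: 13 benzyl 2,4-dihydroxy-6-pentylbenzoate, via acylketene 3,5,7-trioxododec-1-en-1-one 10 (not isolated), via benzyl 3,5,7-trioxododecanoate 11 (not isolated), via benzyl 2-hydroxy-4,6-dioxo-2-pentylcyclohexane-1-carboxylate 12 (not isolated)
Conditions: 9 (1.1 equiv), PhMe, 110 °C; then K2CO3, iPrOH/CH2Cl2, rt; then HCl in iPrOH, rt
Reagents that add atoms: none
Why: At 110 °C the dioxinone ring of 8 undergoes retro-[4+2] fragmentation with loss of acetone to give acylketene 10, which alcohol 9 captures at the ketene carbon to give the β,δ,ζ-triketo ester 11; this is the standard thermolysis and trapping chemistry of 2,2-dimethyl-1,3-dioxin-4-ones. Carbonate then enolises 11 reversibly, and the C2 carbanion, stabilised by the ester and the C3 ketone, adds to the C7 ketone to form the C2–C7 bond (ring A C1–C6) in aldol 12. The closure is 6-exo-trig at the C7 carbonyl; in enolate terms it is 6-(enolendo)-exo-trig when the enolate is written through C3 and 6-(enolexo)-exo-trig when written through the ester carbonyl, and both are favoured by Baldwin's rules. Elimination of the tertiary hydroxyl (E1cB, completed by HCl) and enolisation of the two ring ketones should give arene 13 irreversibly, which drains all preceding equilibria; the closest known reaction type is the biomimetic aldol aromatisation of 3,5,7-triketo esters to resorcylates. The two stereocentres of 12 are transient and are erased on aromatisation, so no stereocontrol is required. The selectivity needed is the C2-to-C7 aldol over Claisen closure of C6 onto the ester carbonyl, the C8-to-C3 aldol, and attack of an enol oxygen on a carbonyl to give pyranones. C4 and C6 are more acidic than C2, but the C4 enolate has no six-membered carbocyclic closure open to it and the C6 enolate only the Claisen path with expulsion of benzyl oxide, which carbonate at room temperature does not drive; C8 is singly activated and not appreciably enolised; and acid, which favours O-cyclisation, is added only after the C–C bond exists. A slight excess of 9 keeps intermolecular capture of 10 ahead of capture by an internal enol oxygen, and the isopropanol cosolvent avoids ester exchange.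

Step 5
Reactants: 14 3,5-dimethoxybenzaldehyde
Product: 15 1,3-dimethoxy-5-(prop-1-en-1-yl)benzene (E/Z mixture)
Conditions: EtPPh3Br, KOtBu, THF, 0 °C → rt
Reagents that add atoms: ethyltriphenylphosphonium bromide, CC[P+](c1ccccc1)(c1ccccc1)c1ccccc1.[Br-]
Why: Wittig olefination of an aryl aldehyde with an unstabilised ylide. The alkene geometry is irrelevant because the double bond is saturated in step 6.

Step 6
Reactants: 15 1,3-dimethoxy-5-(prop-1-en-1-yl)benzene (E/Z mixture)
Product: 16 1,3-dimethoxy-5-propylbenzene
Conditions: H2 (1 atm), Pd/C (10% Pd), EtOAc, rt
Reagents that add atoms: none
Why: Heterogeneous catalytic hydrogenation of a styrene-type double bond. The arene and the aryl methyl ethers are inert at this pressure and temperature.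

Step 7
Reactants: 16 1,3-dimethoxy-5-propylbenzene
Product: 18 2,4-dimethoxy-6-propylbenzaldehyde, via aryl iminium chloride 17 (not isolated)
Conditions: POCl3, DMF, 0 → 80 °C; then ice-water
Reagents that add atoms: N,N-dimethylformamide, CN(C)C=O; water, O
Why: Vilsmeier–Haack formylation. The chloroiminium electrophile should enter para to one methoxy group and ortho to the other, because para activation outweighs the doubly ortho-activated but shielded position between the two methoxy groups, as is usual for 5-alkylresorcinol dimethyl ethers. Water then hydrolyses iminium salt 17 to the aldehyde.

Step 8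
Reactants: 18 2,4-dimethoxy-6-propylbenzaldehyde
Product: 19 2,4-dimethoxy-6-propylbenzoic acid
Conditions: NaClO2, NaH2PO4, 2-methyl-2-butene (excess), tBuOH/H2O, rt
Reagents that add atoms: sodium chlorite, [Na+].[O-]Cl=O
Why: Pinnick oxidation converts the hindered aryl aldehyde to the acid under buffered conditions. The excess alkene removes hypochlorous acid so that the electron-rich ring is not chlorinated.

Step 9
Reactants: 19 2,4-dimethoxy-6-propylbenzoic acid
Product: 20 2,4-dimethoxy-6-propylbenzoyl chloride
Conditions: (COCl)2, DMF (cat.), CH2Cl2, 0 °C → rt
Reagents that add atoms: oxalyl chloride, O=C(Cl)C(Cl)=O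
Why: Acid chloride formation through the catalytic chloroiminium species from DMF and oxalyl chloride. The other products are gases, and the crude chloride is used directly.

Step 10
Reactants: 13 benzyl 2,4-dihydroxy-6-pentylbenzoate; 20 2,4-dimethoxy-6-propylbenzoyl chloride
Product: 21 benzyl 4-[(2,4-dimethoxy-6-propylbenzoyl)oxy]-2-hydroxy-6-pentylbenzoate
Conditions: Et3N, DMAP (cat.), CH2Cl2, 0 °C → rt
Reagents that add atoms: none
Why: Nucleophilic acyl substitution (DMAP-catalysed esterification of a phenol by an aroyl chloride). The 2-OH of 13 is locked in a hydrogen bond to the ester carbonyl and is flanked by the ester, so the more acidic, unhindered 4-OH should be acylated when one equivalent of 20 is used.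

Step 11
Reactants: 21 benzyl 4-[(2,4-dimethoxy-6-propylbenzoyl)oxy]-2-hydroxy-6-pentylbenzoate
Product: 22 benzyl 4-[(2,4-dimethoxy-6-propylbenzoyl)oxy]-2-methoxy-6-pentylbenzoate
Conditions: MeI, K2CO3, DMF, rt → 40 °C
Reagents that add atoms: iodomethane, CI
Why: Williamson O-methylation of the remaining hydrogen-bonded phenol with carbonate in a dipolar aprotic solvent. The depside carbonyl is shielded by a methoxy and a propyl group and no hydroxide or alkoxide is present, so the ester link and the benzyl ester should survive.

Step 12
Reactants: 22 benzyl 4-[(2,4-dimethoxy-6-propylbenzoyl)oxy]-2-methoxy-6-pentylbenzoate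
Product: 23 4-[(2,4-dimethoxy-6-propylbenzoyl)oxy]-2-methoxy-6-pentylbenzoic acid
Conditions: H2 (1 atm), Pd/C (10% Pd), EtOAc, rt
Reagents that add atoms: none
Why: Hydrogenolysis of the benzylic C–O bond frees the carboxylic acid under neutral conditions. The aryl ester, the methyl ethers and both arenes are inert, and the decarboxylation-prone product sees neither acid nor base.

## Compound list

1 | 2,2,6-trimethyl-4H-1,3-dioxin-4-one | CC1=CC(=O)OC(C)(C)O1 | starting material
2 | lithium 2,2-dimethyl-6-methylidene-6H-1,3-dioxin-4-olate (lithium dienolate of 1) | [Li+].[O-]C1=CC(=C)OC(C)(C)O1 | intermediate (not isolated)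
3 | 2,2-dimethyl-6-(2-oxopropyl)-4H-1,3-dioxin-4-one | CC(=O)CC1=CC(=O)OC(C)(C)O1 | intermediate
4 | hexanoyl chloride | CCCCCC(Cl)=O | starting material
5 | N-methoxy-N-methylhexanamide | CCCCCC(=O)N(C)OC | intermediate
6 | dilithium 3-(2,2-dimethyl-4-oxido-6H-1,3-dioxin-6-ylidene)prop-1-en-2-olate (dianion of 3) | [Li+].[Li+].[O-]C(=C)C=C1C=C([O-])OC(C)(C)O1 | intermediate (not isolated)
7 | dilithium 1-(2,2-dimethyl-4-oxo-4H-1,3-dioxin-6-yl)-4-[methoxy(methyl)amino]non-1-ene-2,4-bis(olate) (racemic) | [Li+].[Li+].CCCCCC([O-])(N(C)OC)CC([O-])=CC1=CC(=O)OC(C)(C)O1 | intermediate (not isolated)
8 | 6-(2,4-dioxononyl)-2,2-dimethyl-4H-1,3-dioxin-4-one | CCCCCC(=O)CC(=O)CC1=CC(=O)OC(C)(C)O1 | intermediate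
9 | benzyl alcohol | OCc1ccccc1 | starting material
10 | 3,5,7-trioxododec-1-en-1-one (acylketene) | CCCCCC(=O)CC(=O)CC(=O)C=C=O | intermediate (not isolated)
11 | benzyl 3,5,7-trioxododecanoate | CCCCCC(=O)CC(=O)CC(=O)CC(=O)OCc1ccccc1 | intermediate (not isolated)
12 | benzyl 2-hydroxy-4,6-dioxo-2-pentylcyclohexane-1-carboxylate (mixture of racemic diastereomers and enol tautomers) | CCCCCC1(O)CC(=O)CC(=O)C1C(=O)OCc1ccccc1 | intermediate (not isolated)
13 | benzyl 2,4-dihydroxy-6-pentylbenzoate | CCCCCc1cc(O)cc(O)c1C(=O)OCc1ccccc1 | intermediate
14 | 3,5-dimethoxybenzaldehyde | COc1cc(C=O)cc(OC)c1 | starting material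
15 | 1,3-dimethoxy-5-(prop-1-en-1-yl)benzene (E/Z mixture) | CC=Cc1cc(OC)cc(OC)c1 | intermediate
16 | 1,3-dimethoxy-5-propylbenzene | CCCc1cc(OC)cc(OC)c1 | intermediate
17 | N-[(2,4-dimethoxy-6-propylphenyl)methylidene]-N-methylmethanaminium chloride | CCCc1cc(OC)cc(OC)c1C=[N+](C)C.[Cl-] | intermediate (not isolated)
18 | 2,4-dimethoxy-6-propylbenzaldehyde | CCCc1cc(OC)cc(OC)c1C=O | intermediate
19 | 2,4-dimethoxy-6-propylbenzoic acid | CCCc1cc(OC)cc(OC)c1C(=O)O | intermediate
20 | 2,4-dimethoxy-6-propylbenzoyl chloride | CCCc1cc(OC)cc(OC)c1C(Cl)=O | intermediate
21 | benzyl 4-[(2,4-dimethoxy-6-propylbenzoyl)oxy]-2-hydroxy-6-pentylbenzoate | CCCCCc1cc(OC(=O)c2c(CCC)cc(OC)cc2OC)cc(O)c1C(=O)OCc1ccccc1 | intermediate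
22 | benzyl 4-[(2,4-dimethoxy-6-propylbenzoyl)oxy]-2-methoxy-6-pentylbenzoate | CCCCCc1cc(OC(=O)c2c(CCC)cc(OC)cc2OC)cc(OC)c1C(=O)OCc1ccccc1 | intermediate
23 | 4-[(2,4-dimethoxy-6-propylbenzoyl)oxy]-2-methoxy-6-pentylbenzoic acid | CCCCCc1cc(OC(=O)c2c(CCC)cc(OC)cc2OC)cc(OC)c1C(=O)O | target

## Step count and risk

Total step count: 12. Longest linear sequence: 8 steps (steps 5 to 12, from 14). The ring A branch from 1 is 6 steps (1, 3, 4, 10, 11, 12); step 2 is a one-step side branch.

**Step 4 (key step).** The polycarbonyl chain may close in another mode (attack of an enol oxygen on a carbonyl, or Claisen closure of C6 onto the ester), or the acylketene may be captured by an internal enol oxygen before the alcohol adds. All these paths start from the same intermediates and differ only in rate. Fallback: set out from 8 and aromatise before the dioxinone is opened. Et3N in CH2Cl2 at room temperature should effect aldol closure of the dioxinone C5 position onto the distal ketone, followed by dehydration, to give 7-hydroxy-2,2-dimethyl-5-pentyl-4H-1,3-benzodioxin-4-one F1; no ketene and no free triketo ester occur on this path. Opening of the acetonide lactone of F1 with excess NaOCH2Ph (made from 9 and NaH in THF) would then give 13, where the route is rejoined.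

**Step 3.** Acylation by the amide may be too slow at the temperature the dianion tolerates, and on warming the dianion can decay by attack on the dioxinone carbonyl or by proton exchange. Fallback: set out from 3 and trap the same dianion at −78 °C with hexanal, a much faster electrophile, to give the aldol 6-(4-hydroxy-2-oxononyl)-2,2-dimethyl-4H-1,3-dioxin-4-one F2 (racemic). Oxidation of the secondary alcohol with Dess–Martin periodinane in CH2Cl2 would then give 8.

**Step 10.** Acyl transfer from the doubly ortho-substituted aroyl chloride may be slow, so that hydrolysis or a second acylation at O2 competes. Fallback: set out from acid 19 and phenol 13, bypassing 20. Trifluoroacetic anhydride in toluene should convert 19 into 2,4-dimethoxy-6-propylbenzoic trifluoroacetic anhydride F3, which ionises to a donor-stabilised acylium ion. That electrophile is far less sensitive to ortho substitution and acylates the unchelated 4-OH of 13 without base, returning to the route at 21.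

**Step 11.** Alkylation of the hydrogen-bonded phenol may be slow, and forcing it invites cleavage or intermolecular transfer of the aroyl group by phenoxide. Fallback: change the order of events, setting out from 13. Selective 4-O-allylation (allyl bromide, K2CO3, acetone) should give benzyl 2-hydroxy-6-pentyl-4-(prop-2-en-1-yloxy)benzoate F4. Methylation of the 2-OH can then be forced without risk to an aryl ester (MeI, K2CO3, DMF, 60 °C) to give benzyl 2-methoxy-6-pentyl-4-(prop-2-en-1-yloxy)benzoate F5. Deallylation with catalytic Pd(PPh3)4 and morpholine would give benzyl 4-hydroxy-2-methoxy-6-pentylbenzoate F6, and acylation of F6 with 20 (Et3N, DMAP, CH2Cl2) returns to the route at 22.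

## Further compounds

F1 | step 4 | 7-hydroxy-2,2-dimethyl-5-pentyl-4H-1,3-benzodioxin-4-one | CCCCCc1cc(O)cc2OC(C)(C)OC(=O)c12
F2 | step 3 | 6-(4-hydroxy-2-oxononyl)-2,2-dimethyl-4H-1,3-dioxin-4-one (racemic) | CCCCCC(O)CC(=O)CC1=CC(=O)OC(C)(C)O1
F3 | step 10 | 2,4-dimethoxy-6-propylbenzoic trifluoroacetic anhydride | CCCc1cc(OC)cc(OC)c1C(=O)OC(=O)C(F)(F)F
F4 | step 11 | benzyl 2-hydroxy-6-pentyl-4-(prop-2-en-1-yloxy)benzoate | CCCCCc1cc(OCC=C)cc(O)c1C(=O)OCc1ccccc1
F5 | step 11 | benzyl 2-methoxy-6-pentyl-4-(prop-2-en-1-yloxy)benzoate | CCCCCc1cc(OCC=C)cc(OC)c1C(=O)OCc1ccccc1
F6 | step 11 | benzyl 4-hydroxy-2-methoxy-6-pentylbenzoate | CCCCCc1cc(O)cc(OC)c1C(=O)OCc1ccccc1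
A1 | alternative 1 | dimethyl malonate | COC(=O)CC(=O)OC
A2 | alternative 1 | (E)-hept-3-en-2-one | CCC/C=C/C(C)=O
A3 | alternative 1 | methyl 2-hydroxy-4-oxo-6-propylcyclohex-2-ene-1-carboxylate (racemic, trans enantiomer drawn) | CCC[C@@H]1CC(=O)C=C(O)[C@H]1C(=O)OC
A4 | alternative 1 | methyl 2,4-dihydroxy-6-propylbenzoate | CCCc1cc(O)cc(O)c1C(=O)OC
A5 | alternative 2 | benzyl oct-2-ynoate | CCCCCC#CC(=O)OCc1ccccc1
A6 | alternative 2 | 1,1-dimethoxy-3-(trimethylsilyloxy)buta-1,3-diene | COC(OC)=CC(=C)O[Si](C)(C)C
A7 | alternative 2 | benzyl 4-hydroxy-2-methoxy-6-pentylbenzoate | CCCCCc1cc(O)cc(OC)c1C(=O)OCc1ccccc1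
A8 | alternative 3 | 2-iodo-1,5-dimethoxy-3-propylbenzene | CCCc1cc(OC)cc(OC)c1I
A9 | alternative 3 | carbon monoxide | [C-]#[O+]
A10 | alternative 3 | benzyl 4-[(2,4-dimethoxy-6-propylbenzoyl)oxy]-2-methoxy-6-pentylbenzoate | CCCCCc1cc(OC(=O)c2c(CCC)cc(OC)cc2OC)cc(OC)c1C(=O)OCc1ccccc1
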